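59.7% of the electrophile in the larch flask is still unreacted at 10.0 h, with product at 41.7% and gaining slowly, and what I do at 15 h hangs on that stall.

all flasks: electrophile 1.3 M; temperature 20 °C

| flask | nucleophile | protic impurity | remark | time |
|---|---|---|---|---|
| larch | 1.1 equiv | 0.26 M | the very flask that is asked about, followed so far |  |
| flask | 1.10 equiv | 0.260 M |  | 15 h |

larch run (percent of the electrophile charged)

| time / h | product / % | electrophile / % |
|---|---|---|
| 2.00 | 21.3 | 78.0 |
| 4.00 | 30.4 | 68.4 |
| 5.00 | 32.4 | 66.5 |
| 8.00 | 38.6 | 60.7 |
| 10.0 | 41.7 | 59.7 |

(scatter of a reading: 1 percentage point)

- product that was removed still counts
- the earlier runs do not show what temperature does; that part of a forecast is a guess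

- dawn: at 15 h raise the temperature by 15 K, then wait 15 h
- dusk: at 15 h take out 90% of the product then present, then wait 15 h
- noon: change nothing and wait 15 h more

* product, in percent of the electrophile first charged, at 15 h
* what to do for the largest gain in product; "none" if nothing gains more than 2 percentage points (dawn / dusk / noon / none)
* product present, with what was taken out counted in, in percent of the electrophile first charged, after dusk
* product present, with what was taken out counted in, in percent of the electrophile first charged, after noon

I count turnovers of nucleophile in this flask. If each protic impurity takes one nucleophile, c(protic impurity)/c(electrophile) costs 0.200 equivalents, which leaves a spare of 0.900 equivalents. At one nucleophile per product that would allow 90.0%, but the last reading is about half of this and flattening. So I suppose that each product costs two nucleophiles, one built in and one held by the acid set free as protonated nucleophile. The spare divided by two is then my stall yield 45.0%, the product at which two nucleophiles per product have spent the spare.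

I therefore expect product just under 45.0% at 15 h. On this count, taking product out returns no nucleophile, so dusk and noon should end level, close to that yield. Warming is a guess from these runs, but it may loosen the hold on the protonated nucleophile, so I would choose dawn.

The forecast differs: 46% now, 50% after noon, 68% after dusk, and dusk as best. It reasons: “Removing product helps under either mechanism.”

The flask gives 43.5% at 15 h. Dusk and noon both end at 45.7%, gains of 2.2 percentage points and 2.2 points, so the forecast's dusk stands 22 points too high. Dawn gains 8.3 points, and the best choice is dawn.

    electrophile + nucleophile → acid set free + product (k = 0.00210 M⁻¹ min⁻¹, Ea = 86.0 kJ mol⁻¹)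
    nucleophile + acid set free ⇌ protonated nucleophile, settled at all times (K = 1800 M⁻¹, ΔH = −81.0 kJ mol⁻¹)
    nucleophile + protic impurity → quenched reagent (k = 0.0210 M⁻¹ min⁻¹, Ea = 78.0 kJ mol⁻¹)
    (constants at 20 °C)

In this flask the step of nucleophile with protic impurity had 99.5% of its turnover up to 15 h behind it at 7.50 h, while the step of electrophile with nucleophile had 61% of its own turnover up to 15 h behind it at 3.00 h. At 15.0 h free nucleophile stood at 3.19% of its charge, beside 0.559 M protonated nucleophile and 0.259 M quenched reagent, and product lay 1.5 points under the stall yield; left untouched for 150 h, this flask reaches 49.2%, past that yield, so the count marks a stall and not a wall. For the neighbour flask charged with 0.10 M of protic impurity, the same count gives a stall yield of 51.2%. The computed flask reaches 48.9% at 15.0 h.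

All runs were computed from invented constants; the scatter is artificial.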